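## The problem

The target is a 3,3''-biflavanone. Unit 1 is liquiritigenin-type (7-hydroxy ring A, locants C2–C4), unit 2 is naringenin-type (5,7-dihydroxy ring A, locants C2''–C4''). They are joined by the C3–C3'' bond between two α-keto methines, and each carries a 4-hydroxyphenyl ring B on C2 or C2''. The four contiguous stereocentres C2–C3–C3''–C2'' are 2S,3R,3''R,2''S: both pyranone rings are 2,3-trans and the molecule is pseudo-C2-symmetric, the halves differing only in the 5-hydroxyl of unit 2. A synthesis must therefore make a hindered bond between two secondary carbons as a cross-union, not a homodimerisation, and must select the chiral (R,R) over the meso-like (R,S) relation at C3/C3''. C3 and C3'' are enolisable and should settle trans to the aryl group on the neighbouring carbon, so C2 and C2'' can control them; C2 and C2'' are 1,4-related, cannot control each other, and must each be set absolutely. The ring system is fragile: base opens a flavanone by E1cB loss of the ring A phenoxide from the C3 enolate, erasing C2 and C3, and a free 4'-hydroxyl adds a quinone methide path for C2 epimerisation, so the phenols should stay capped until the end and be released under neutral conditions. The enabling feature is the chain C4–C3–C3''–C4'': it is a 1,4-diketone in which each carbonyl carbon is tied back, through ring A and O1 (or O1''), to the carbon next to its own α-carbon (C2 or C2''). C3–C3'' can thus be read as a former C≡C bond that has taken up two aroyl anion equivalents and two hydrogens, each acyl group arriving on a tether of exactly the length of ring C.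

## Retrosynthesis

**16 to 15.** The five O–H bonds are traced back to benzyl ethers in 15. Benzyl is chosen because hydrogenolysis is neutral, and because an ether on the 4'-oxygen closes the quinone methide path at C2 throughout the route.

**15 to 12 (key disconnection).** The two acyl–Cα bonds C4–C3 and C4''–C3'' are cut, and C3–C3'' is raised to an alkyne. This gives dialdehyde 12, the bis(2-formylaryl) ether of a 1,4-diarylbut-2-yne-1,4-diol. The neighbouring cuts are weaker. Cutting C3–C3'' leaves the cross-coupling and the (R,R)/(R,S) choice unsolved. Cutting the O1–C2 bonds leaves an achiral bis-chalcone. Compound 12 has no ring C, no 1,4-diketone and only two stereocentres, both of the simple carbinol type and both R. The forward reaction must add each formyl C–H across the alkyne: first as a hydroacylation (ring closure 6-exo-dig), then as a Stetter addition to the enone just formed (6-exo-trig). C3 and C3'' must then settle trans to C2 and C2''.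

**12 to 8 and 10 (through 11).** The aryl ether bond O1''–C2'' is cut to the propargylic alcohol 8 and the salicylaldehyde 10. A Mitsunobu reaction forms it with inversion, so 8 must be S at the carbinol. The formyl group of unit 1 is carried in 8 as a dimethyl acetal, which is removed from 11 in the same operation.

**10 to 9.** Two O–benzyl bonds are cut to 2,4,6-trihydroxybenzaldehyde 9. The forward step relies on the chelated ortho-hydroxyl staying free.

**8 to 7 and 1.** The C2''–C3'' bond is cut to the terminal alkyne 7 and aldehyde 1. A catalytic asymmetric alkynylation sets the second carbinol independently of the first. Because the two centres are set by separate catalyst-controlled events, an error at either one becomes a diastereomer that can be separated, not the enantiomer.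

**7 to 5 (through 6).** The acetal and the alkyne C–H are traced back to the free aldehyde and the C-silyl alkyne of 5. The acetal is needed only so that the alkynylzinc species in the step to 8 sees a single aldehyde.

**5 to 3 and 4.** The aryl ether bond O1–C2 is cut to the propargylic alcohol 3 and the commercial salicylaldehyde 4; the Mitsunobu reaction again inverts S to R.

**3 to 1 and 2.** The C2–C3 bond is cut to aldehyde 1 and ethynyltrimethylsilane 2, joined by the same asymmetric alkynylation. Ring B and C2 of both halves thus come from one cheap aldehyde.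

## Roads not taken

**Alternative 1:** cut C3–C3'' (the obvious dimer disconnection). Benzyl-protected (S)-liquiritigenin A1 and (S)-naringenin A2 would be joined by oxidative enolate coupling, for example through the mixed diisopropylsilyl bis-enol ether A3 and (NH4)2Ce(NO3)6. Each flavanone needs its own enantioselective synthesis. Their enolates carry a β-aryloxy leaving group and are prone to E1cB ring opening. The new bond lies between two hindered secondary centres, and nothing reliable selects the (R,R) over the (R,S) relation at C3/C3''. The chosen plan never forms C3–C3'' as a single bond: it is the alkyne of the precursor, and the cross-union is decided by two ordinary carbonyl additions.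

**Alternative 2:** cut both O1–C2 bonds. The 1,4-diketone A4 would be condensed with two equivalents of 1 to the bis-chalcone A5, which closes by double oxa-Michael addition. This is short, but A5 is achiral: four stereocentres arise in two cyclisations and two protonations. Equilibration can give trans rings but cannot choose between the chiral and the meso-like series or fix the absolute configuration. A chiral catalyst would have to control an α-branched, twisted chalcone twice. The chosen plan holds C2 and C2'' configurationally defined before any ring is closed.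

**Alternative 3:** cut both C2–aryl bonds. The flat 3,3'-bichromone A6 would take up two para-benzyloxyphenyl groups from an arylboron reagent under a chiral rhodium catalyst such as [RhCl(C2H4)2]2 with a chiral diene, with C3/C3'' relayed as in the chosen plan. The idea is attractive, but each chromone is α-substituted, the second addition meets a 3-sec-alkyl chromone next to a peri 5-alkoxy group, and the arylation conditions are basic enough to open the products. The chosen plan sets the same two centres by aldehyde alkynylation and makes the C–C bonds at C3 and C3'' intramolecularly.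

Key step: step 7

Remarks on the chemistry. The sense of induction of the zinc–ProPhenol alkynylation is assumed from aryl aldehyde precedent; the ligand antipode that gives the S carbinol is the one used (written as R,R below). 2,3-trans (diequatorial) is taken as the thermodynamically preferred arrangement of a 3-substituted flavanone.

## Route

Step 1
Reactants: 1 4-(benzyloxy)benzaldehyde; 2 ethynyltrimethylsilane
Product: 3 (S)-1-[4-(benzyloxy)phenyl]-3-(trimethylsilyl)prop-2-yn-1-ol
Conditions: (R,R)-ProPhenol (10 mol%), Me2Zn (3 equiv), Ph3PO (20 mol%), 2 (3 equiv), toluene, 0 °C; aq NH4Cl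
Reagents that add atoms: none
Why: Catalytic enantioselective alkynylation (dinuclear zinc–ProPhenol, alkynylzinc addition to an aryl aldehyde); the chiral zinc complex selects the aldehyde face and sets the S carbinol.

Step 2
Reactants: 3 (S)-1-[4-(benzyloxy)phenyl]-3-(trimethylsilyl)prop-2-yn-1-ol; 4 4-(benzyloxy)-2-hydroxybenzaldehyde
Product: 5 4-(benzyloxy)-2-{[(1R)-1-[4-(benzyloxy)phenyl]-3-(trimethylsilyl)prop-2-yn-1-yl]oxy}benzaldehyde
Conditions: PPh3, DIAD, toluene, −20 °C to rt
Reagents that add atoms: none
Why: Mitsunobu etherification; SN2 attack of the acidic, hydrogen-bonded phenol on the oxyphosphonium ion inverts the carbinol (S to R). The silyl group shields the alkyne terminus against SN2′ attack, and the non-polar solvent at low temperature holds back ionisation of the benzylic centre.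

Step 3
Reactants: 5 4-(benzyloxy)-2-{[(1R)-1-[4-(benzyloxy)phenyl]-3-(trimethylsilyl)prop-2-yn-1-yl]oxy}benzaldehyde
Product: 7 4-(benzyloxy)-2-{[(1S)-1-[4-(benzyloxy)phenyl]prop-2-yn-1-yl]oxy}-1-(dimethoxymethyl)benzene, via silyl alkyne acetal 6 (not isolated)
Conditions: HC(OMe)3, PPTS (cat.), MeOH, rt; then K2CO3, rt
Reagents that add atoms: trimethyl orthoformate COC(OC)OC; methanol CO
Why: Acid-catalysed acetalisation with orthoformate as water scavenger masks the formyl group against the alkynylzinc chemistry of step 4; carbonate-mediated methanolysis then removes the C-silyl group. The stereocentre is not involved.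

Step 4
Reactants: 7 4-(benzyloxy)-2-{[(1S)-1-[4-(benzyloxy)phenyl]prop-2-yn-1-yl]oxy}-1-(dimethoxymethyl)benzene; 1 4-(benzyloxy)benzaldehyde
Product: 8 (1S,4R)-4-[5-(benzyloxy)-2-(dimethoxymethyl)phenoxy]-1,4-bis[4-(benzyloxy)phenyl]but-2-yn-1-ol
Conditions: (R,R)-ProPhenol (20 mol%), Me2Zn (3 equiv), Ph3PO (40 mol%), 1 (2 equiv), toluene, 0 °C; aq NH4Cl
Reagents that add atoms: none
Why: Second zinc–ProPhenol alkynylation, now with the alkyne as limiting partner; the catalyst sets the new carbinol S, since the existing centre lies on the far side of the linear alkyne and should exert little bias. A wrong-handed addition gives a diastereomer that chromatography can remove.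

Step 5
Reactants: 9 2,4,6-trihydroxybenzaldehyde
Product: 10 2,4-bis(benzyloxy)-6-hydroxybenzaldehyde
Conditions: BnBr (2.1 equiv), K2CO3, DMF, 0 °C to rt
Reagents that add atoms: benzyl bromide BrCc1ccccc1
Why: Williamson etherification; after two benzylations the remaining hydroxyl is held in a hydrogen bond to the formyl oxygen and is the least nucleophilic, so alkylation should stop at the dibenzyl ether.

Step 6
Reactants: 8 (1S,4R)-4-[5-(benzyloxy)-2-(dimethoxymethyl)phenoxy]-1,4-bis[4-(benzyloxy)phenyl]but-2-yn-1-ol; 10 2,4-bis(benzyloxy)-6-hydroxybenzaldehyde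
Product: 12 4-(benzyloxy)-2-{[(1R,4R)-4-[3,5-bis(benzyloxy)-2-formylphenoxy]-1,4-bis[4-(benzyloxy)phenyl]but-2-yn-1-yl]oxy}benzaldehyde, via acetal bis-ether 11 (not isolated)
Conditions: PPh3, DIAD, toluene, −20 °C to rt; then concentrate, PPTS, acetone–H2O, rt
Reagents that add atoms: water O
Why: Mitsunobu etherification with inversion (S to R), followed by mild hydrolysis of the electron-rich aryl dimethyl acetal. The bulky substituent on the far alkyne carbon disfavours SN2′ attack, and a loss of configuration here would give a separable diastereomer.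

Step 7
Reactants: 12 4-(benzyloxy)-2-{[(1R,4R)-4-[3,5-bis(benzyloxy)-2-formylphenoxy]-1,4-bis[4-(benzyloxy)phenyl]but-2-yn-1-yl]oxy}benzaldehyde
Product: 15 (2S,3R)-7-(benzyloxy)-2-[4-(benzyloxy)phenyl]-3-{(2S,3R)-5,7-bis(benzyloxy)-2-[4-(benzyloxy)phenyl]-4-oxochroman-3-yl}chroman-4-one, via enone aldehyde 13 (not isolated), via enone aldehyde 14 (not isolated)
Conditions: 3-mesityl-5,6,7,8-tetrahydro-4H-cyclohepta[d]thiazol-3-ium perchlorate (20 mol%), K2CO3 (40 mol%), THF, 70 °C
Reagents that add atoms: none
Why: N-heterocyclic carbene umpolung cascade of alkyne hydroacylation and intramolecular Stetter reaction, each known for 2-(propargyloxy)benzaldehydes and for salicylaldehyde-tethered enones, and known as a hydroacylation–Stetter sequence. The carbene adds to one formyl group to give a Breslow enaminol, which bonds to the proximal alkyne carbon while its O–H proton passes to the distal carbon (Conia-ene-like syn addition), closing the first pyranone ring 6-exo-dig and giving E-enone 13 (unit 1 aldehyde first) or 14 (unit 2 aldehyde first). The exocyclic enone is the acceptor for the Breslow intermediate of the remaining aldehyde, which closes the second pyranone ring 6-exo-trig at the β-carbon and leaves an enol in the first ring that tautomerises to the 1,4-diketone, so both orders converge on 15. C2 and C2'' are not touched: the R,R centres of 12 become 2S and 2''S by change of descriptor only. The α-centre formed in the Stetter closure should arise anti to the neighbouring aryl group through a chair-like transition state, and the other by protonation of the enol. Both are α-keto methines, so the carbonate should equilibrate them to the diequatorial 2,3-trans arrangement in each ring, which with 2S,2''S is the 3R,3''R series of the target. The step needs 6-exo over 7-endo closure (fixed by tether length), no 1,3-hydrogen shift of the exocyclic enone into the flavone (weak heterogeneous base, fast intramolecular trapping), and no E1cB opening of the rings (capped 4'-oxygens, no alkoxide base).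

Step 8
Reactants: 15 (2S,3R)-7-(benzyloxy)-2-[4-(benzyloxy)phenyl]-3-{(2S,3R)-5,7-bis(benzyloxy)-2-[4-(benzyloxy)phenyl]-4-oxochroman-3-yl}chroman-4-one
Product: 16 (2S,3R)-7-hydroxy-2-(4-hydroxyphenyl)-3-[(2S,3R)-5,7-dihydroxy-2-(4-hydroxyphenyl)-4-oxochroman-3-yl]chroman-4-one (CNP0138443.1)
Conditions: H2 (1 atm), Pd/C, EtOAc–MeOH, rt
Reagents that add atoms: none
Why: Hydrogenolysis of five aryl benzyl ethers under neutral conditions; no base is present, so neither the E1cB nor the quinone methide path to C2/C3 scrambling is opened. Aryl ketones conjugated to electron-rich rings should be slow to reduce.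

## Compound list

1 | 4-(benzyloxy)benzaldehyde | O=Cc1ccc(OCc2ccccc2)cc1 | starting material
2 | ethynyltrimethylsilane | C#C[Si](C)(C)C | starting material
3 | (S)-1-[4-(benzyloxy)phenyl]-3-(trimethylsilyl)prop-2-yn-1-ol | O[C@H](C#C[Si](C)(C)C)c1ccc(OCc2ccccc2)cc1 | intermediate
4 | 4-(benzyloxy)-2-hydroxybenzaldehyde | O=Cc1ccc(OCc2ccccc2)cc1O | starting material
5 | 4-(benzyloxy)-2-{[(1R)-1-[4-(benzyloxy)phenyl]-3-(trimethylsilyl)prop-2-yn-1-yl]oxy}benzaldehyde | O=Cc1ccc(OCc2ccccc2)cc1O[C@@H](C#C[Si](C)(C)C)c1ccc(OCc2ccccc2)cc1 | intermediate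
6 | {(3R)-3-[5-(benzyloxy)-2-(dimethoxymethyl)phenoxy]-3-[4-(benzyloxy)phenyl]prop-1-yn-1-yl}trimethylsilane | COC(OC)c1ccc(OCc2ccccc2)cc1O[C@@H](C#C[Si](C)(C)C)c1ccc(OCc2ccccc2)cc1 | intermediate (not isolated)
7 | 4-(benzyloxy)-2-{[(1S)-1-[4-(benzyloxy)phenyl]prop-2-yn-1-yl]oxy}-1-(dimethoxymethyl)benzene | COC(OC)c1ccc(OCc2ccccc2)cc1O[C@@H](C#C)c1ccc(OCc2ccccc2)cc1 | intermediate
8 | (1S,4R)-4-[5-(benzyloxy)-2-(dimethoxymethyl)phenoxy]-1,4-bis[4-(benzyloxy)phenyl]but-2-yn-1-ol | COC(OC)c1ccc(OCc2ccccc2)cc1O[C@@H](C#C[C@@H](O)c1ccc(OCc2ccccc2)cc1)c1ccc(OCc2ccccc2)cc1 | intermediate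
9 | 2,4,6-trihydroxybenzaldehyde | O=Cc1c(O)cc(O)cc1O | starting material
10 | 2,4-bis(benzyloxy)-6-hydroxybenzaldehyde | O=Cc1c(O)cc(OCc2ccccc2)cc1OCc1ccccc1 | intermediate
11 | 2,4-bis(benzyloxy)-6-{[(1R,4R)-4-[5-(benzyloxy)-2-(dimethoxymethyl)phenoxy]-1,4-bis[4-(benzyloxy)phenyl]but-2-yn-1-yl]oxy}benzaldehyde | COC(OC)c1ccc(OCc2ccccc2)cc1O[C@@H](C#C[C@H](Oc1cc(OCc2ccccc2)cc(OCc2ccccc2)c1C=O)c1ccc(OCc2ccccc2)cc1)c1ccc(OCc2ccccc2)cc1 | intermediate (not isolated)
12 | 4-(benzyloxy)-2-{[(1R,4R)-4-[3,5-bis(benzyloxy)-2-formylphenoxy]-1,4-bis[4-(benzyloxy)phenyl]but-2-yn-1-yl]oxy}benzaldehyde | O=Cc1ccc(OCc2ccccc2)cc1O[C@@H](C#C[C@H](Oc1cc(OCc2ccccc2)cc(OCc2ccccc2)c1C=O)c1ccc(OCc2ccccc2)cc1)c1ccc(OCc2ccccc2)cc1 | intermediate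
13 | (2R,3E)-7-(benzyloxy)-2-[4-(benzyloxy)phenyl]-3-{(2S)-2-[3,5-bis(benzyloxy)-2-formylphenoxy]-2-[4-(benzyloxy)phenyl]ethylidene}chroman-4-one | O=C1c2ccc(OCc3ccccc3)cc2O[C@H](c2ccc(OCc3ccccc3)cc2)/C1=C\[C@H](Oc1cc(OCc2ccccc2)cc(OCc2ccccc2)c1C=O)c1ccc(OCc2ccccc2)cc1 | intermediate (not isolated)
14 | (2R,3E)-5,7-bis(benzyloxy)-2-[4-(benzyloxy)phenyl]-3-{(2S)-2-[5-(benzyloxy)-2-formylphenoxy]-2-[4-(benzyloxy)phenyl]ethylidene}chroman-4-one | O=C1c2c(OCc3ccccc3)cc(OCc3ccccc3)cc2O[C@H](c2ccc(OCc3ccccc3)cc2)/C1=C\[C@H](Oc1cc(OCc2ccccc2)ccc1C=O)c1ccc(OCc2ccccc2)cc1 | intermediate (not isolated)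
15 | (2S,3R)-7-(benzyloxy)-2-[4-(benzyloxy)phenyl]-3-{(2S,3R)-5,7-bis(benzyloxy)-2-[4-(benzyloxy)phenyl]-4-oxochroman-3-yl}chroman-4-one | O=C1c2ccc(OCc3ccccc3)cc2O[C@H](c2ccc(OCc3ccccc3)cc2)[C@H]1[C@H]1C(=O)c2c(OCc3ccccc3)cc(OCc3ccccc3)cc2O[C@@H]1c1ccc(OCc2ccccc2)cc1 | intermediate
16 | (2S,3R)-7-hydroxy-2-(4-hydroxyphenyl)-3-[(2S,3R)-5,7-dihydroxy-2-(4-hydroxyphenyl)-4-oxochroman-3-yl]chroman-4-one | O=C1c2ccc(O)cc2O[C@H](c2ccc(O)cc2)[C@H]1[C@H]1C(=O)c2c(O)cc(O)cc2O[C@@H]1c1ccc(O)cc1 | target

## Step count and risk

Total: 8 steps. Longest linear sequence: 7 steps (1, 2, 3, 4, 6, 7, 8); step 5 is a one-step side branch.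

**Step 7 (key step).** Three processes are most likely to go wrong.
- Breslow intermediate formation may be slow at the di-ortho-substituted, electron-rich formyl group of unit 2, so the cascade could stall after the first ring closure.
- The stalled exocyclic enone could undergo a base-mediated 1,3-hydrogen shift into the ring, which would erase C2.
- Equilibration at C3/C3'' may be incomplete.

Fallback (radical chain in place of polar umpolung), setting out from 12 and returning at 15. Chlorite oxidation (NaClO2, NaH2PO4, 2-methyl-2-butene, t-BuOH–H2O) should give the diacid F1. PhSeSePh and Bu3P should convert it into the bis(Se-phenyl) selenoester F2. Slow addition of Bu3SnH with AIBN in benzene at 80 °C should generate an aroyl radical that closes 6-exo-dig on the alkyne; the second aroyl radical then adds 6-exo-trig to the β-carbon of the resulting enone, a polarity-matched Giese addition. A brief Et3N treatment would finish the equilibration at C3/C3'' to 15.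

**Step 2.** The oxyphosphonium ion of a para-benzyloxybenzylic propargylic alcohol may ionise in part, causing loss of configuration, or react SN2′. Fallback (C–O bond formed at the aryl carbon, carbinol untouched), setting out from 1 and 2 and returning at 5. Step 1 run with the antipodal ligand gives the (R)-alcohol F3. Its potassium alkoxide (KN(SiMe3)2, THF, 0 °C) displaces fluoride from commercial 4-(benzyloxy)-2-fluorobenzonitrile by SNAr with retention to give the nitrile ether F4. Reduction with i-Bu2AlH (toluene, −78 °C) and aqueous acid work-up gives 5.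

**Step 4.** With the alkyne as limiting partner, conversion or facial selectivity of the zinc–ProPhenol addition may fall, and methyl transfer from Me2Zn to 1 may compete. Fallback (carbinol set by reduction instead of addition), setting out from 7 and returning at 8. The lithium acetylide of 7 (n-BuLi, THF, −78 °C) adds to 1 to give the epimeric carbinols F5. MnO2 oxidises them to the ynone F6. Transfer hydrogenation with RuCl(p-cymene)(TsDPEN) (antipode chosen for the S carbinol) in HCO2H–Et3N gives 8.

**Step 6.** The same ionisation as in step 2 may occur on a valuable substrate, and the activated benzylic aryl ethers may solvolyse during acetal hydrolysis. Fallback (SNAr with retention), setting out from 7 and 1 and returning at 12. Step 4 run with the antipodal ligand gives the (1R,4R)-alcohol F7. The fluoronitrile F8 is made from 2,4,6-trifluorobenzonitrile and benzyl alcohol (2 equiv, NaH, THF). The potassium alkoxide of F7 displaces the fluoride of F8 (KN(SiMe3)2, THF–DMF, warming) to give the nitrile acetal ether F9. i-Bu2AlH followed by aqueous acid converts the nitrile into the formyl group and unmasks the acetal, giving 12.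

**Step 8.** Hydrogenolysis of the benzylic C2–O1 and C2''–O1'' ring bonds or reduction of the aryl ketones may compete with removal of five benzyl groups. Fallback (Lewis-acid dealkylation instead of reduction), from 15 directly to 16: BCl3 with pentamethylbenzene as cation scavenger in CH2Cl2 at −78 °C. No new compound is made.

## Further compounds

F1 | step 7 | 4-(benzyloxy)-2-{[(1R,4R)-4-[3,5-bis(benzyloxy)-2-carboxyphenoxy]-1,4-bis[4-(benzyloxy)phenyl]but-2-yn-1-yl]oxy}benzoic acid | OC(=O)c1ccc(OCc2ccccc2)cc1O[C@@H](C#C[C@H](Oc1cc(OCc2ccccc2)cc(OCc2ccccc2)c1C(O)=O)c1ccc(OCc2ccccc2)cc1)c1ccc(OCc2ccccc2)cc1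
F2 | step 7 | bis(Se-phenyl) selenoester of F1 | O=C([Se]c1ccccc1)c1ccc(OCc2ccccc2)cc1O[C@@H](C#C[C@H](Oc1cc(OCc2ccccc2)cc(OCc2ccccc2)c1C(=O)[Se]c1ccccc1)c1ccc(OCc2ccccc2)cc1)c1ccc(OCc2ccccc2)cc1
F3 | step 2 | (R)-1-[4-(benzyloxy)phenyl]-3-(trimethylsilyl)prop-2-yn-1-ol | O[C@@H](C#C[Si](C)(C)C)c1ccc(OCc2ccccc2)cc1
F4 | step 2 | 4-(benzyloxy)-2-{[(1R)-1-[4-(benzyloxy)phenyl]-3-(trimethylsilyl)prop-2-yn-1-yl]oxy}benzonitrile | N#Cc1ccc(OCc2ccccc2)cc1O[C@@H](C#C[Si](C)(C)C)c1ccc(OCc2ccccc2)cc1
F5 | step 4 | (1RS,4R)-4-[5-(benzyloxy)-2-(dimethoxymethyl)phenoxy]-1,4-bis[4-(benzyloxy)phenyl]but-2-yn-1-ol (carbinol epimers) | COC(OC)c1ccc(OCc2ccccc2)cc1O[C@@H](C#CC(O)c1ccc(OCc2ccccc2)cc1)c1ccc(OCc2ccccc2)cc1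
F6 | step 4 | (4R)-4-[5-(benzyloxy)-2-(dimethoxymethyl)phenoxy]-1,4-bis[4-(benzyloxy)phenyl]but-2-yn-1-one | COC(OC)c1ccc(OCc2ccccc2)cc1O[C@@H](C#CC(=O)c1ccc(OCc2ccccc2)cc1)c1ccc(OCc2ccccc2)cc1
F7 | step 6 | (1R,4R)-4-[5-(benzyloxy)-2-(dimethoxymethyl)phenoxy]-1,4-bis[4-(benzyloxy)phenyl]but-2-yn-1-ol | COC(OC)c1ccc(OCc2ccccc2)cc1O[C@@H](C#C[C@H](O)c1ccc(OCc2ccccc2)cc1)c1ccc(OCc2ccccc2)cc1
F8 | step 6 | 2,4-bis(benzyloxy)-6-fluorobenzonitrile | N#Cc1c(F)cc(OCc2ccccc2)cc1OCc1ccccc1
F9 | step 6 | 2,4-bis(benzyloxy)-6-{[(1R,4R)-4-[5-(benzyloxy)-2-(dimethoxymethyl)phenoxy]-1,4-bis[4-(benzyloxy)phenyl]but-2-yn-1-yl]oxy}benzonitrile | COC(OC)c1ccc(OCc2ccccc2)cc1O[C@@H](C#C[C@H](Oc1cc(OCc2ccccc2)cc(OCc2ccccc2)c1C#N)c1ccc(OCc2ccccc2)cc1)c1ccc(OCc2ccccc2)cc1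
F0 | step 8 | none | none
A1 | alternative 1 | (2S)-7-(benzyloxy)-2-[4-(benzyloxy)phenyl]chroman-4-one | O=C1C[C@@H](c2ccc(OCc3ccccc3)cc2)Oc2cc(OCc3ccccc3)ccc12
A2 | alternative 1 | (2S)-5,7-bis(benzyloxy)-2-[4-(benzyloxy)phenyl]chroman-4-one | O=C1C[C@@H](c2ccc(OCc3ccccc3)cc2)Oc2cc(OCc3ccccc3)cc(OCc3ccccc3)c12
A3 | alternative 1 | mixed diisopropylsilyl bis-enol ether of A1 and A2 | CC(C)[Si](OC1=C[C@@H](c2ccc(OCc3ccccc3)cc2)Oc2cc(OCc3ccccc3)ccc12)(OC1=C[C@@H](c2ccc(OCc3ccccc3)cc2)Oc2cc(OCc3ccccc3)cc(OCc3ccccc3)c12)C(C)C
A4 | alternative 2 | 1-[4-(benzyloxy)-2-hydroxyphenyl]-4-[2,4-bis(benzyloxy)-6-hydroxyphenyl]butane-1,4-dione | O=C(CCC(=O)c1c(O)cc(OCc2ccccc2)cc1OCc1ccccc1)c1ccc(OCc2ccccc2)cc1O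
A5 | alternative 2 | (2E,3E)-2,3-bis[4-(benzyloxy)benzylidene]-1-[4-(benzyloxy)-2-hydroxyphenyl]-4-[2,4-bis(benzyloxy)-6-hydroxyphenyl]butane-1,4-dione | O=C(c1ccc(OCc2ccccc2)cc1O)/C(=C/c1ccc(OCc2ccccc2)cc1)/C(=C\c1ccc(OCc2ccccc2)cc1)C(=O)c1c(O)cc(OCc2ccccc2)cc1OCc1ccccc1
A6 | alternative 3 | 5,7-bis(benzyloxy)-3-[7-(benzyloxy)-4-oxo-4H-chromen-3-yl]-4H-chromen-4-one | O=c1c(-c2coc3cc(OCc4ccccc4)cc(OCc4ccccc4)c3c2=O)coc2cc(OCc3ccccc3)ccc12
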